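Reckon this flask by the half-life of its coupling partner, because each product formed takes one partner.

in all of them: left-handed substrate 0.020 M; right-handed substrate 0.020 M; free catalyst 0.71 mol%; impurity 47 µM

| charge | coupling partner | remark | time |
|---|---|---|---|
| Monday's | 1.4 equiv | run made earlier |  |
| Friday's | 2.2 equiv | run made earlier |  |
| flask | 1.00 equiv |  | 3.0 h |

| run | time / h | left-handed product / % | right-handed product / % | left-handed substrate / % |
|---|---|---|---|---|
| Monday's | 0.167 | 5.6 | 9.8 | 44.2 |
| Monday's | 0.500 | 14.9 | 21.7 | 36.5 |
| Monday's | 0.833 | 21.7 | 27.3 | 30.5 |
| Monday's | 1.33 | 28.0 | 30.2 | 25.8 |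
| Monday's | 2.00 | 31.5 | 33.3 | 23.9 |
| Monday's | 2.50 | 32.8 | 33.7 | 22.8 |
| Monday's | 3.00 | 33.3 | 34.0 | 20.4 |
| Friday's | 0.250 | 13.5 | 22.3 | 37.5 |
| Friday's | 0.333 | 17.7 | 24.8 | 34.4 |
| Friday's | 0.500 | 23.8 | 32.3 | 27.7 |
| Friday's | 0.833 | 35.0 | 38.9 | 18.7 |
| Friday's | 1.33 | 43.7 | 42.6 | 11.7 |
| Friday's | 2.00 | 47.8 | 45.4 | 6.2 |
| Friday's | 3.00 | 48.1 | 47.5 | 3.8 |

(each reading ± 0.5 percentage points)

- free catalyst is single-handed; left-handed substrate and right-handed substrate are mirror images of each other, charged as a racemate, each of them at the stated concentration
- the analysis behind the earlier runs scatters by 0.5 percentage points, standard deviation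
- steps under discussion: free catalyst + left-handed substrate <-> catalyst intermediate A; free catalyst + right-handed substrate <-> catalyst intermediate B; coupling partner + catalyst intermediate A -> free catalyst + left-handed product; coupling partner + catalyst intermediate B -> free catalyst + right-handed product; left-handed product <-> right-handed product; 2 free catalyst -> spent catalyst A; free catalyst + impurity -> spent catalyst B
- an excess is the difference of the two amounts in percent of their sum
- an excess is below zero if the other one leads

1. excess of left-handed product over right-handed product in the product at 20 min
2. excess of left-handed product over right-handed product in the product at 3.0 h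
3. part of the left-handed substrate and right-handed substrate charged together that has reacted at 3.0 h

Charged at 1.00 equiv on the left-handed substrate, the partner caps the flask's products at 50.0 % of both substrates, less than the whole charge, so it is the limiting reagent. Substrate held on the catalyst counts as reacted without being product, in this flask at most 0.355 % of both substrates. Monday, with the flask's catalyst and impurity charges, has a cap of 70.0 %. The partner unused there, cap minus both products, reads 54.6 % at 0.167 h and 21.0 % at 0.833 h. This gives the partner half-life, the time in which unused partner halves at the early pace: 0.483 h.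

Two extreme flasks can be solved at once. At that pace throughout, 3.0 h is 6.21 half-lives and the products reach 49.3 %. At Monday's late half-life, read as 1.06 h, they reach 43.0 %. The flask should lie between them and nearer the first, because at its cap 50.0 % of the substrates is unreacted, more than Monday's 32.7 % at its end. Scaling Monday's final share of its cap to this flask gives 48.1 %, so this reckoning commits to the span from there to 49.3 %.

The forecast gives −23 % (−27 % to −19 %), −1.3 % (−3.5 % to −0.3 %) and 48.3 % (46.5 % to 49.5 %), holding that “the flask is capped at 50%”.

The simulation gives −22.5 %, −0.982 % and 49.2 %, each inside the forecast's range.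

    free catalyst + left-handed substrate ⇌ catalyst intermediate A (K = 96.0 /M, k = 190 /M/s)
    free catalyst + right-handed substrate ⇌ catalyst intermediate B (K = 390 /M, k = 360 /M/s)
    coupling partner + catalyst intermediate A → free catalyst + left-handed product (k = 8.00 /M/s)
    coupling partner + catalyst intermediate B → free catalyst + right-handed product (k = 3.90 /M/s)
    left-handed product ⇌ right-handed product (k = 2.00 × 10⁻⁴ /s)
    2 free catalyst → spent catalyst A (k = 3.60 /M/s)
    free catalyst + impurity → spent catalyst B (k = 700 /M/s)

The flask's conversion of 49.2 % stands above 48.1 % and close to 49.3 %. At the end the flask keeps 1.9 % of its partner unbound, less than the 62 % of its left-handed substrate, against 1.35 % from 6.21 half-lives of 0.483 h. For a neighbour flask at 1.8 mol% of free catalyst, scaling by the catalyst the impurity leaves shortens the half-life to 0.147 h, so 3.0 h is 20.4 half-lives and the products should reach the cap. The neighbour holds 24.9 % and 25.1 % of the two products, with 0 % of its partner left and 50.3 % of its substrates reacted.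

All runs are calculated from invented constants; the scatter is artificial.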